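**Retrosynthetic overview**

1. Atoms are cited in the indene numbering of the target (C1, C2 ketone, C3=C3a, C4–O, C5, C6, C7–CO2H, C7a–CH3; ring A = cyclopentenone, ring B = cyclohexane). Enabling feature: O4 and the C7 carboxyl carbon are cis-1,4 across ring B and C3a is at the carbonyl level. O4–C(=O)–C7 can therefore be closed to a lactone bridge, and the resulting 2-oxabicyclo[2.2.2]octane-3,6-dione is the formal Diels–Alder adduct of 5-hydroxy-2-pyrone (C4=C3a(OH)–C7a=C7) with a two-carbon unit (C5–C6).
2. Key disconnection: C4–C5 and C6–C7, made together by an amine-catalysed asymmetric [4+2] annulation of 2H-pyran-2,5(6H)-dione with acrolein. The formyl group is then excised (acrolein as ethylene equivalent), which erases all isomerism at the dienophile carbons.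
3. The temporary lactone bridge (absent from the target) locks O4/C7 cis and makes C4 and C7 non-enolisable bridgeheads. It directs quaternisation of C7a (allyl, then CH3 syn to the lactone) and, after Wacker/aldol closure of ring A, the C1 alkylation (anti to the cage).
4. Late stage: lactone hydrolysis, 4-methoxybenzyl ester, Yamaguchi esterification of O4 with (2E,4E,6R)-4,6-dimethylocta-2,4-dienoic acid (Wittig/HWE from (R)-2-methylbutan-1-ol), acidolysis, oxidation of the allylic alcohol to the enal.
5. Ring order: pyranone (from furfuryl alcohol) → ring B as lactone-bridged bicycle (key step) → ring A → lactone bridge cleaved.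

Key step: step 3

Assumption: (R)-2-methylbutan-1-ol is treated as a purchasable building block (the antipode of the common fusel-oil alcohol).

**Route**

Step 1
Reactants: 1 furfuryl alcohol
Product: 2 6-hydroxy-2H-pyran-3(6H)-one (racemic lactol)
Conditions: NBS, NaHCO3, THF/H2O (4:1), 0 °C
Reagents that add atoms: water, O
Why: Achmatowicz oxidative ring expansion of a 2-furylcarbinol should give the pyranone lactol, whose single stereocentre is removed in step 2.

Step 2
Reactants: 2 6-hydroxy-2H-pyran-3(6H)-one
Product: 3 2H-pyran-2,5(6H)-dione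
Conditions: CrO3, H2SO4, acetone/H2O, 0 °C
Reagents that add atoms: none
Why: Chromic acid oxidation of the lactol to the lactone, the usual follow-up of the Achmatowicz reaction, should give the keto lactone, which is used without delay because it is both a C–H acid and an ene-dione.

Step 3
Reactants: 3 2H-pyran-2,5(6H)-dione; 4 acrolein
Product: 7 (1S,4S)-3,7-dioxo-2-oxabicyclo[2.2.2]octane-5-carbaldehyde (both epimers at the formyl-bearing carbon), via hydroxypyrone tautomer 5 (not isolated), via Michael adduct 6 (not isolated)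
Conditions: (R)-2-[diphenyl(trimethylsilyloxy)methyl]pyrrolidine (20 mol %), PhCO2H (20 mol %), toluene, −20 °C to rt
Reagents that add atoms: none
Why: Proposed new method: the secondary amine converts acrolein into an iminium ion, the enol tautomer 5 (a cyclic diene locked s-cis, C4=C3a(OH)–C7a=C7) adds through C4 to the β-carbon to give the enamine of 6 (C4–C5 bond), and this enamine adds to C7, the β-carbon of the ring enone, with return of C3a to the ketone (C6–C7 bond), so that both bonds arise in one iminium–enamine Michael/Michael sequence that is formally a Diels–Alder reaction of a 5-hydroxy-2-pyrone. The closest known reaction types are the amine-base-catalysed asymmetric Diels–Alder reactions of 3-hydroxy-2-pyrones and the secondary-amine-catalysed Michael/Michael [4+2] annulations of enals, neither of which has been shown on the 5-oxygenated pyranone. Ring B closes by intramolecular Michael addition of the enamine carbon to the ring enone (6-endo-trig for the carbocycle, 6-exo-trig when counted through the lactone ring), which at the same time creates the 2-oxabicyclo[2.2.2]octane. The bridgehead stereocentres C4 and C7 must be cis because the two-carbon unit can only bridge one face of the pyranone, and their absolute sense is set by the catalyst in the ring closure: the enamine is expected to react through the face remote from the CPh2(OSiMe3) group with its nitrogen over the C3a carbonyl (endo, synclinal Michael topology), and since the C4 stereocentre of 6 is α to the ketone and epimerises through the enol, both enantiomers of 6 should funnel into the matched closure (dynamic, stereoconvergent). The step needs C- rather than O-alkylation of the enol and endo selectivity in the closure, the first secured by the soft iminium acceptor and by the reversibility of O-adducts and hemiacetals against the irreversible second C–C bond, the second by the charge-paired endo transition state; the formyl-bearing C6 is left uncontrolled on purpose because step 4 removes it.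

Step 4
Reactants: 7 (1S,4S)-3,7-dioxo-2-oxabicyclo[2.2.2]octane-5-carbaldehyde
Product: 8 (1S,4R)-2-oxabicyclo[2.2.2]octane-3,6-dione
Conditions: RhCl(PPh3)3 (1.05 equiv), toluene, 110 °C
Reagents that add atoms: none
Why: Tsuji–Wilkinson decarbonylation (insertion into the formyl C–H bond, CO extrusion, reductive elimination) should replace CHO by H, so that both C6 epimers converge on one compound while the non-enolisable bridgeheads C4 and C7 keep their configuration.

Step 5
Reactants: 8 (1S,4R)-2-oxabicyclo[2.2.2]octane-3,6-dione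
Product: 9 (1S,4R)-5-(prop-2-en-1-yl)-2-oxabicyclo[2.2.2]octane-3,6-dione (epimers at the allylated carbon C7a)
Conditions: LiN(iPr)2, THF, −78 °C; allyl bromide, DMPU, −78 to −30 °C
Reagents that add atoms: allyl bromide, C=CCBr
Why: Ketone enolate alkylation that is regiospecific because the ketone can enolise only toward C7a, the other α-carbon C4 being a bridgehead (Bredt strain); the configuration of the new centre is irrelevant since it is enolised again in step 6.

Step 6
Reactants: 9 (1S,4R)-5-(prop-2-en-1-yl)-2-oxabicyclo[2.2.2]octane-3,6-dione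
Product: 10 (1S,4R,5S)-5-methyl-5-(prop-2-en-1-yl)-2-oxabicyclo[2.2.2]octane-3,6-dione
Conditions: LiN(iPr)2, THF, −78 °C; MeI, −78 to −20 °C
Reagents that add atoms: iodomethane, CI
Why: Alkylation of the fully substituted enolate should create the quaternary C7a with methyl entering from the face syn to the lactone bridge (flat O–C=O, no inward C–H) and not from the face screened by the inward hydrogens of the C5–C6 bridge, so that CH3 ends up cis to O4 and to the C7 carboxyl carbon and the allyl group points toward the C5–C6 bridge.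

Step 7
Reactants: 10 (1S,4R,5S)-5-methyl-5-(prop-2-en-1-yl)-2-oxabicyclo[2.2.2]octane-3,6-dione
Product: 11 (1S,4R,5S)-5-methyl-5-(2-oxopropyl)-2-oxabicyclo[2.2.2]octane-3,6-dione
Conditions: PdCl2 (10 mol %), CuCl (30 mol %), O2 (1 atm), DMF/H2O (7:1), rt
Reagents that add atoms: water, O
Why: Tsuji–Wacker oxidation of the terminal alkene should give the methyl ketone with Markovnikov selectivity without touching the lactone or any stereocentre.

Step 8
Reactants: 11 (1S,4R,5S)-5-methyl-5-(2-oxopropyl)-2-oxabicyclo[2.2.2]octane-3,6-dione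
Product: 13 (4S,7R,7aS)-4-hydroxy-7a-methyl-2-oxo-2,4,5,6,7,7a-hexahydro-1H-indene-7-carboxylic acid 4,7-lactone (tricyclic enone lactone), via aldol 12 (not isolated)
Conditions: TsOH·H2O (20 mol %), toluene, 90 °C, removal of water
Reagents that add atoms: none
Why: Acid-catalysed intramolecular aldol condensation of the 1,4-diketone (cyclopentenone annulation) should close ring A because only the methyl carbon can reach the non-enolisable C3a ketone and a furan cannot form at the quaternary C7a; acid is chosen over alkoxide so that the aldol oxygen, which lies syn to the lactone bridge, does not open the lactone by transacylation.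

Step 9
Reactants: 14 2-methylidenepropane-1,3-diol
Product: 15 2-({[tert-butyl(dimethyl)silyl]oxy}methyl)prop-2-en-1-ol
Conditions: NaH (1.0 equiv), THF, 0 °C; TBSCl (1.0 equiv), rt
Reagents that add atoms: tert-butyldimethylsilyl chloride, CC(C)(C)[Si](C)(C)Cl
Why: O-silylation of a symmetrical diol through its sparingly soluble monosodium alkoxide should favour the mono-ether.

Step 10
Reactants: 15 2-({[tert-butyl(dimethyl)silyl]oxy}methyl)prop-2-en-1-ol
Product: 16 {[2-(bromomethyl)prop-2-en-1-yl]oxy}(tert-butyl)dimethylsilane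
Conditions: CBr4, PPh3, CH2Cl2, 0 °C
Reagents that add atoms: tetrabromomethane, BrC(Br)(Br)Br
Why: Appel bromination converts the primary allylic alcohol into the bromide under neutral conditions that leave the silyl ether intact.

Step 11
Reactants: 13 tricyclic enone lactone; 16 {[2-(bromomethyl)prop-2-en-1-yl]oxy}(tert-butyl)dimethylsilane
Product: 17 (1R,4S,7R,7aS)-1-[2-({[tert-butyl(dimethyl)silyl]oxy}methyl)prop-2-en-1-yl]-4-hydroxy-7a-methyl-2-oxo-2,4,5,6,7,7a-hexahydro-1H-indene-7-carboxylic acid 4,7-lactone
Conditions: LiN(SiMe3)2, THF, −78 °C; 16, DMPU, −78 to −30 °C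
Reagents that add atoms: none
Why: Kinetic α′-deprotonation of the cyclopentenone at C1 (the γ-position C4 is a bridgehead) and SN2 alkylation with the allylic bromide should set C1 as R, because the inner face of the enolate is blocked by the C5–C6 bridge of the lactone cage and the electrophile therefore enters cis to the angular methyl.

Step 12
Reactants: 17 C1-alkylated tricyclic lactone
Product: 18 (1R,4S,7R,7aS)-1-[2-({[tert-butyl(dimethyl)silyl]oxy}methyl)prop-2-en-1-yl]-4-hydroxy-7a-methyl-2-oxo-2,4,5,6,7,7a-hexahydro-1H-indene-7-carboxylic acid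
Conditions: LiOH, THF/H2O (3:1), 0 °C; then dilute HCl to pH 3
Reagents that add atoms: lithium hydroxide, [Li+].[OH-]
Why: Saponification of the strained bridged lactone by acyl–oxygen cleavage should release the C4 hydroxyl and the C7 carboxylic acid with retention at both centres, and C1 should stay in its expected preferred configuration (side chain trans to the C7 branch on C7a) even if it epimerises.

Step 13
Reactants: 18 hydroxy acid
Product: 19 4-methoxybenzyl (1R,4S,7R,7aS)-1-[2-({[tert-butyl(dimethyl)silyl]oxy}methyl)prop-2-en-1-yl]-4-hydroxy-7a-methyl-2-oxo-2,4,5,6,7,7a-hexahydro-1H-indene-7-carboxylate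
Conditions: KHCO3, 4-methoxybenzyl chloride, NaI (cat.), DMF, rt
Reagents that add atoms: 4-methoxybenzyl chloride, COc1ccc(CCl)cc1
Why: SN2 O-alkylation of the carboxylate is selective over the hindered secondary alcohol under weakly basic conditions and masks the acid as an acid-labile ester.

Step 14
Reactants: 20 (R)-2-methylbutan-1-ol
Product: 22 (2E,4R)-2,4-dimethylhex-2-enal, via (R)-2-methylbutanal 21 (not isolated)
Conditions: TEMPO (5 mol %), PhI(OAc)2, CH2Cl2, 0 °C to rt; then Ph3P=C(CH3)CHO, 40 °C
Reagents that add atoms: 2-(triphenylphosphoranylidene)propanal, CC(C=O)=P(c1ccccc1)(c1ccccc1)c1ccccc1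
Why: Oxoammonium oxidation followed in the same flask by a Wittig reaction with the stabilised formyl ylide should give the E-enal without isolation of the volatile, epimerisable α-branched aldehyde, whose stereocentre comes from 20.

Step 15
Reactants: 22 (2E,4R)-2,4-dimethylhex-2-enal
Product: 23 ethyl (2E,4E,6R)-4,6-dimethylocta-2,4-dienoate
Conditions: (EtO)2P(O)CH2CO2Et, NaH, THF, 0 °C to rt
Reagents that add atoms: triethyl phosphonoacetate, CCOC(=O)CP(=O)(OCC)OCC
Why: Horner–Wadsworth–Emmons olefination of the enal with the stabilised phosphonate anion should give the 2E-dienoate.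

Step 16
Reactants: 23 ethyl (2E,4E,6R)-4,6-dimethylocta-2,4-dienoate
Product: 24 (2E,4E,6R)-4,6-dimethylocta-2,4-dienoic acid
Conditions: LiOH, THF/MeOH/H2O, rt; then dilute HCl
Reagents that add atoms: lithium hydroxide, [Li+].[OH-]
Why: Ester saponification, which leaves the diene geometry and the remote C6 stereocentre untouched.

Step 17
Reactants: 19 hydroxy 4-methoxybenzyl ester; 24 (2E,4E,6R)-4,6-dimethylocta-2,4-dienoic acid
Product: 26 4-methoxybenzyl (1R,4S,7R,7aS)-1-[2-({[tert-butyl(dimethyl)silyl]oxy}methyl)prop-2-en-1-yl]-4-{[(2E,4E,6R)-4,6-dimethylocta-2,4-dienoyl]oxy}-7a-methyl-2-oxo-2,4,5,6,7,7a-hexahydro-1H-indene-7-carboxylate, via mixed anhydride 25 (not isolated)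
Conditions: 2,4,6-trichlorobenzoyl chloride, Et3N, THF, rt; then 19, DMAP, toluene, rt to 40 °C
Reagents that add atoms: none
Why: Yamaguchi esterification, in which DMAP attacks the less hindered dienoyl carbonyl of the mixed anhydride, should acylate the axial allylic C4 hydroxyl with retention, since no C–O bond at C4 is broken.

Step 18
Reactants: 26 fully protected ester
Product: 27 (1R,4S,7R,7aS)-4-{[(2E,4E,6R)-4,6-dimethylocta-2,4-dienoyl]oxy}-1-[2-(hydroxymethyl)prop-2-en-1-yl]-7a-methyl-2-oxo-2,4,5,6,7,7a-hexahydro-1H-indene-7-carboxylic acid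
Conditions: TFA/CH2Cl2/H2O (20:80:1), anisole, 0 °C; aqueous work-up at pH 4
Reagents that add atoms: none
Why: Acidolysis removes the 4-methoxybenzyl ester (SN1, cation trapped by anisole) and the primary silyl ether in one operation, while the C4 ester should survive because ionisation at C4 would place a cation next to the electron-poor enone.

Step 19
Reactants: 27 hydroxy acid
Product: 28 (1R,4S,7R,7aS)-4-{[(2E,4E,6R)-4,6-dimethylocta-2,4-dienoyl]oxy}-1-(2-formylprop-2-en-1-yl)-7a-methyl-2-oxo-2,4,5,6,7,7a-hexahydro-1H-indene-7-carboxylic acid (target)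
Conditions: 1,1,1-triacetoxy-1,1-dihydro-1,2-benziodoxol-3(1H)-one (DMP), CH2Cl2, 0 °C to rt
Reagents that add atoms: none
Why: Hypervalent-iodine oxidation of the only free (primary allylic) hydroxyl should unveil the sensitive 2-methylidene aldehyde last, under conditions that tolerate the free carboxylic acid.

**Compound list**

1 | furfuryl alcohol | OCc1ccco1 | starting material
2 | 6-hydroxy-2H-pyran-3(6H)-one (racemic) | O=C1COC(O)C=C1 | intermediate
3 | 2H-pyran-2,5(6H)-dione | O=C1COC(=O)C=C1 | intermediate
4 | acrolein | C=CC=O | starting material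
5 | 5-hydroxy-2H-pyran-2-one (enol tautomer of 3) | OC1=COC(=O)C=C1 | intermediate
6 | 3-(3,6-dioxo-3,6-dihydro-2H-pyran-2-yl)propanal (Michael adduct, epimerising) | O=CCCC1OC(=O)C=CC1=O | intermediate
7 | (1S,4S)-3,7-dioxo-2-oxabicyclo[2.2.2]octane-5-carbaldehyde (C5 epimers) | O=C1[C@@H](O2)CC(C=O)[C@@H](C2=O)C1 | intermediate
8 | (1S,4R)-2-oxabicyclo[2.2.2]octane-3,6-dione | O=C1[C@@H](O2)CC[C@@H](C2=O)C1 | intermediate
9 | (1S,4R)-5-(prop-2-en-1-yl)-2-oxabicyclo[2.2.2]octane-3,6-dione (C5 epimers) | O=C1[C@@H](O2)CC[C@@H](C2=O)C1CC=C | intermediate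
10 | (1S,4R,5S)-5-methyl-5-(prop-2-en-1-yl)-2-oxabicyclo[2.2.2]octane-3,6-dione | O=C1[C@@H](O2)CC[C@@H](C2=O)[C@@]1(CC=C)C | intermediate
11 | (1S,4R,5S)-5-methyl-5-(2-oxopropyl)-2-oxabicyclo[2.2.2]octane-3,6-dione | O=C1[C@@H](O2)CC[C@@H](C2=O)[C@@]1(CC(C)=O)C | intermediate
12 | (4S,7R,7aS)-3a,4-dihydroxy-7a-methyl-2-oxooctahydro-1H-indene-7-carboxylic acid 4,7-lactone (aldol, C3a undefined) | C1C(=O)CC2(O)[C@@H](O3)CC[C@@H](C3=O)[C@@]21C | intermediate
13 | (4S,7R,7aS)-4-hydroxy-7a-methyl-2-oxo-2,4,5,6,7,7a-hexahydro-1H-indene-7-carboxylic acid 4,7-lactone | C1C(=O)C=C2[C@@H](O3)CC[C@@H](C3=O)[C@@]21C | intermediate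
14 | 2-methylidenepropane-1,3-diol | C=C(CO)CO | starting material
15 | 2-({[tert-butyl(dimethyl)silyl]oxy}methyl)prop-2-en-1-ol | C=C(CO)CO[Si](C)(C)C(C)(C)C | intermediate
16 | {[2-(bromomethyl)prop-2-en-1-yl]oxy}(tert-butyl)dimethylsilane | C=C(CBr)CO[Si](C)(C)C(C)(C)C | intermediate
17 | (1R,4S,7R,7aS)-1-[2-({[tert-butyl(dimethyl)silyl]oxy}methyl)prop-2-en-1-yl]-4-hydroxy-7a-methyl-2-oxo-2,4,5,6,7,7a-hexahydro-1H-indene-7-carboxylic acid 4,7-lactone | C=C(CO[Si](C)(C)C(C)(C)C)C[C@H]1C(=O)C=C2[C@@H](O3)CC[C@@H](C3=O)[C@@]21C | intermediate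
18 | (1R,4S,7R,7aS)-1-[2-({[tert-butyl(dimethyl)silyl]oxy}methyl)prop-2-en-1-yl]-4-hydroxy-7a-methyl-2-oxo-2,4,5,6,7,7a-hexahydro-1H-indene-7-carboxylic acid | C=C(CO[Si](C)(C)C(C)(C)C)C[C@H]1C(=O)C=C2[C@@H](O)CC[C@@H](C(=O)O)[C@@]21C | intermediate
19 | 4-methoxybenzyl ester of 18 | C=C(CO[Si](C)(C)C(C)(C)C)C[C@H]1C(=O)C=C2[C@@H](O)CC[C@@H](C(=O)OCc3ccc(OC)cc3)[C@@]21C | intermediate
20 | (R)-2-methylbutan-1-ol | CC[C@@H](C)CO | starting material
21 | (R)-2-methylbutanal | CC[C@@H](C)C=O | intermediate
22 | (2E,4R)-2,4-dimethylhex-2-enal | CC[C@@H](C)/C=C(\C)C=O | intermediate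
23 | ethyl (2E,4E,6R)-4,6-dimethylocta-2,4-dienoate | CCOC(=O)/C=C/C(C)=C/[C@H](C)CC | intermediate
24 | (2E,4E,6R)-4,6-dimethylocta-2,4-dienoic acid | OC(=O)/C=C/C(C)=C/[C@H](C)CC | intermediate
25 | (2E,4E,6R)-4,6-dimethylocta-2,4-dienoic 2,4,6-trichlorobenzoic anhydride | O=C(c1c(Cl)cc(Cl)cc1Cl)OC(=O)/C=C/C(C)=C/[C@H](C)CC | intermediate
26 | 4-methoxybenzyl (1R,4S,7R,7aS)-1-[2-({[tert-butyl(dimethyl)silyl]oxy}methyl)prop-2-en-1-yl]-4-{[(2E,4E,6R)-4,6-dimethylocta-2,4-dienoyl]oxy}-7a-methyl-2-oxo-2,4,5,6,7,7a-hexahydro-1H-indene-7-carboxylate | C=C(CO[Si](C)(C)C(C)(C)C)C[C@H]1C(=O)C=C2[C@@H](OC(=O)/C=C/C(C)=C/[C@H](C)CC)CC[C@@H](C(=O)OCc3ccc(OC)cc3)[C@@]21C | intermediate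
27 | (1R,4S,7R,7aS)-4-{[(2E,4E,6R)-4,6-dimethylocta-2,4-dienoyl]oxy}-1-[2-(hydroxymethyl)prop-2-en-1-yl]-7a-methyl-2-oxo-2,4,5,6,7,7a-hexahydro-1H-indene-7-carboxylic acid | C=C(CO)C[C@H]1C(=O)C=C2[C@@H](OC(=O)/C=C/C(C)=C/[C@H](C)CC)CC[C@@H](C(=O)O)[C@@]21C | intermediate
28 | (1R,4S,7R,7aS)-4-{[(2E,4E,6R)-4,6-dimethylocta-2,4-dienoyl]oxy}-1-(2-formylprop-2-en-1-yl)-7a-methyl-2-oxo-2,4,5,6,7,7a-hexahydro-1H-indene-7-carboxylic acid | C=C(C=O)C[C@H]1C(=O)C=C2[C@@H](OC(=O)/C=C/C(C)=C/[C@H](C)CC)CC[C@@H](C(=O)O)[C@@]21C | target

**Step count and risks**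

Total steps: 19. Longest linear sequence: 14 (steps 1–8, 11–13, 17–19, from furfuryl alcohol).

Steps most likely to fail:

1. Step 3 (key step). Enantiocontrol may be eroded if the exo closure competes with the endo closure, because the two give opposite bridgehead configurations once the formyl group is removed. The dione 3 may also be consumed by self-condensation before it meets the iminium ion. If the closure proves cleanly exo, the (S)-catalyst is the matched one. Fallback, from 3, back to the route at 8: O-silylation (TBSOTf, Et3N, CH2Cl2, 0 °C) should give 5-{[tert-butyl(dimethyl)silyl]oxy}-2H-pyran-2-one F1. A thermal normal-demand 2-pyrone Diels–Alder reaction with acrolein (toluene, 60 °C, sealed tube) would give the racemic silyl enol ether adduct 7-{[tert-butyl(dimethyl)silyl]oxy}-3-oxo-2-oxabicyclo[2.2.2]oct-7-ene-5-carbaldehyde F2, all regio- and stereoisomers of which converge later. Dilute HCl in THF unmasks racemic 3,7-dioxo-2-oxabicyclo[2.2.2]octane-5-carbaldehyde F3. Decarbonylation with RhCl(PPh3)3 as in step 4 gives racemic 2-oxabicyclo[2.2.2]octane-3,6-dione F4, whose enantiomers are separated by preparative chromatography on a chiral stationary phase; the (1S,4R) enantiomer is 8.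

2. Step 6. Facial selectivity in the methylation of the tetrasubstituted enolate may be poor, since the lactone bridge and the C5–C6 bridge differ only modestly in size. If the intrinsic preference turns out to be for the C5–C6 face, steps 5 and 6 are simply run in the opposite order. Fallback for low selectivity, from 8, back to the route at 10: methylation first (LiN(iPr)2, MeI) would give (1S,4R)-5-methyl-2-oxabicyclo[2.2.2]octane-3,6-dione F5. Trapping of its enolate on oxygen (LiN(SiMe3)2, allyl chloroformate, THF, −78 °C) would give (1S,4R)-5-methyl-3-oxo-2-oxabicyclo[2.2.2]oct-5-en-6-yl prop-2-en-1-yl carbonate F6. Decarboxylative allylic alkylation (Pd2(dba)3, a chiral phosphinooxazoline ligand such as t-BuPHOX, THF, rt) would then transfer the allyl group to C7a under catalyst control, the ligand antipode that delivers allyl to the face of the C5–C6 bridge being selected, to reach 10.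

3. Step 8. The aldol closure may stall at the hindered C3a ketone, or the aldol oxygen may open the lactone by transacylation, so that the cage needed for step 11 is lost. Fallback, from 11, back to the route at 13: the condensation is run with KOH in THF/H2O, accepting the transacylation (acyl shift to the C3a oxygen, then β-elimination of the carboxylate), which after acidification should give (4S,7R,7aS)-4-hydroxy-7a-methyl-2-oxo-2,4,5,6,7,7a-hexahydro-1H-indene-7-carboxylic acid F7. The bridge is then closed again by lactonisation through the mixed anhydride (2,4,6-trichlorobenzoyl chloride, Et3N; DMAP, toluene), returning to 13.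

**Further compounds**

F1 | step 3 | 5-{[tert-butyl(dimethyl)silyl]oxy}-2H-pyran-2-one | O=C1C=CC(O[Si](C)(C)C(C)(C)C)=CO1
F2 | step 3 | racemic 7-{[tert-butyl(dimethyl)silyl]oxy}-3-oxo-2-oxabicyclo[2.2.2]oct-7-ene-5-carbaldehyde | O=CC1CC2OC(=O)C1C=C2O[Si](C)(C)C(C)(C)C
F3 | step 3 | racemic 3,7-dioxo-2-oxabicyclo[2.2.2]octane-5-carbaldehyde | O=CC1CC2OC(=O)C1CC2=O
F4 | step 3 | racemic 2-oxabicyclo[2.2.2]octane-3,6-dione | O=C1CC2CCC1OC2=O
F5 | step 6 | (1S,4R)-5-methyl-2-oxabicyclo[2.2.2]octane-3,6-dione (C5 epimers) | O=C1[C@@H](O2)CC[C@@H](C2=O)C1C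
F6 | step 6 | (1S,4R)-5-methyl-3-oxo-2-oxabicyclo[2.2.2]oct-5-en-6-yl prop-2-en-1-yl carbonate | C=CCOC(=O)OC1[C@@H](O2)CC[C@@H](C2=O)C=1C
F7 | step 8 | (4S,7R,7aS)-4-hydroxy-7a-methyl-2-oxo-2,4,5,6,7,7a-hexahydro-1H-indene-7-carboxylic acid | C1C(=O)C=C2[C@@H](O)CC[C@@H](C(=O)O)[C@@]21C
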